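The pyrrole ring is cut at N1–C5 and C2–C3: C3 with its C21 chain, C4 and C5 come from henicosyl vinyl ketone, while N1, C2 and the ester come from N-tosylglycine methyl ester. The key step exploits two features of the ring, a C3 that can be a ketone carbon and a C4–C5 unit without substituents; one base-mediated aza-Michael/aldol cascade then forms both bonds and the five-membered ring as a 3-hydroxy-N-tosylpyrrolidine. Its precursors are the terminal C24 enone, made from docosanoic acid, and the sulfonamide ester. Dehydration and loss of sulfinate aromatise the ring without an oxidant.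

Key step: step 4

Assumption: the side chain is unbranched henicosyl (C21H43) and the target is achiral, so the two stereocentres created in step 4 need no control.

Step 1
Reactants: 1 docosanoic acid
Product: 3 N-methoxy-N-methyldocosanamide, via 1-docosanoylimidazole 2 (not isolated)
Conditions: CDI (1.2 equiv), THF, 45 °C; then MeNH(OMe)·HCl (1.5 equiv), rt
Reagents that add atoms: N,O-dimethylhydroxylamine hydrochloride, CNOC.Cl
Why: Amide coupling through an acyl imidazolide: CDI turns the acid into 2 with loss of CO2, the imidazole set free liberates the hydroxylamine from its salt, and this amine then acylates cleanly to the Weinreb amide.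

Step 2
Reactants: 3 N-methoxy-N-methyldocosanamide; 4 vinylmagnesium bromide
Product: 6 tetracos-1-en-3-one, via bromomagnesium hemiaminal 5 (not isolated)
Conditions: THF, 0 °C; then poured into cold 2 M aq. HCl
Reagents that add atoms: none
Why: Weinreb ketone synthesis: the chelated tetrahedral adduct 5 should survive until the quench, so the ketone never meets the Grignard reagent, and inverse addition into cold acid protonates the released N,O-dimethylhydroxylamine before it can add to the enone, which is taken into step 4 without storage.

Step 3
Reactants: 7 glycine methyl ester hydrochloride; 8 p-toluenesulfonyl chloride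
Product: 9 methyl N-tosylglycinate
Conditions: Et3N (2.2 equiv), CH2Cl2, 0 °C to rt
Reagents that add atoms: none
Why: Sulfonylation of a primary amine with a sulfonyl chloride (Hinsberg-type N-tosylation) is fast at this temperature, the ester is untouched by Et3N, and one equivalent of 8 should stop the reaction at the monosulfonamide.

Step 4
Reactants: 9 methyl N-tosylglycinate; 6 tetracos-1-en-3-one
Product: 11 methyl 3-henicosyl-3-hydroxy-1-tosylpyrrolidine-2-carboxylate (racemic; both C2/C3 diastereomers), via aza-Michael adduct 10 (not isolated)
Conditions: DBU (1.0 equiv), THF, 0 °C to rt; 6 added slowly to 9 and DBU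
Reagents that add atoms: none
Why: DBU deprotonates the sulfonamide N–H, and the nitrogen anion adds to the unsubstituted terminal carbon of the enone to form N1–C5 and ketone 10; the glycine CH2, now flanked by the ester and the N-sulfonyl group, is enolised and attacks the ketone to form C2–C3 with the chain on the new carbinol carbon. The closest known reaction type is the Kenner pyrrole synthesis, the aza-Michael/intramolecular aldol annulation of N-sulfonylglycine esters with vinyl ketones. The pyrrolidine ring closes in a 5-(enolexo)-exo-trig aldol, a mode favoured for five-membered rings. The stereocentres at C2 and C3 form without control, as a racemic mixture of diastereomers under a reversible aldol, and both are removed in steps 5 and 6. The step needs N-alkylation before C–C bond formation and 1,4- over 1,2-addition; the far greater acidity of N–H compared with the alpha C–H, the soft sulfonamide anion and the unhindered CH2 terminus of the enone secure this, and so fix the chain at C3 next to the ester. A second Michael addition at C2 should be outrun by the intramolecular aldol, helped by slow addition of the enone.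

Step 5
Reactants: 11 methyl 3-henicosyl-3-hydroxy-1-tosylpyrrolidine-2-carboxylate
Product: 13 methyl 3-henicosyl-1-tosyl-2,5-dihydro-1H-pyrrole-2-carboxylate (racemic), via dichlorophosphate ester 12 (not isolated)
Conditions: POCl3 (3 equiv), pyridine, 0 °C to rt
Reagents that add atoms: none
Why: POCl3/pyridine dehydration: the tertiary hydroxyl is phosphorylated to 12 and pyridine removes a C4 proton in an E2 elimination that destroys the C3 stereocentre, while any C2=C3 isomer formed alongside should be funnelled to the same pyrrole by the base in step 6.

Step 6
Reactants: 13 methyl 3-henicosyl-1-tosyl-2,5-dihydro-1H-pyrrole-2-carboxylate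
Product: 15 methyl 3-henicosyl-1H-pyrrole-2-carboxylate (target), via 2H-pyrrole tautomer 14 (not isolated)
Conditions: DBU (3 equiv), THF, reflux
Reagents that add atoms: none
Why: E1cB elimination followed by tautomerisation: DBU removes the C2 proton, which is allylic and alpha to the ester, the carbanion expels p-toluenesulfinate from nitrogen to give 14, and a proton shift from the ring CH2 to nitrogen, driven by aromatisation, should deliver the achiral pyrrole.

Compound list
1 | docosanoic acid | CCCCCCCCCCCCCCCCCCCCCC(=O)O | starting material
2 | 1-docosanoylimidazole | CCCCCCCCCCCCCCCCCCCCCC(=O)n1ccnc1 | intermediate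
3 | N-methoxy-N-methyldocosanamide | CCCCCCCCCCCCCCCCCCCCCC(=O)N(C)OC | intermediate
4 | vinylmagnesium bromide | C=C[Mg]Br | starting material
5 | bromomagnesium 3-[methoxy(methyl)amino]tetracos-1-en-3-olate (racemic) | CCCCCCCCCCCCCCCCCCCCCC(O[Mg]Br)(C=C)N(C)OC | intermediate
6 | tetracos-1-en-3-one | CCCCCCCCCCCCCCCCCCCCCC(=O)C=C | intermediate
7 | glycine methyl ester hydrochloride | COC(=O)CN.Cl | starting material
8 | p-toluenesulfonyl chloride | Cc1ccc(cc1)S(=O)(=O)Cl | starting material
9 | methyl N-tosylglycinate | COC(=O)CNS(=O)(=O)c1ccc(C)cc1 | intermediate
10 | methyl N-(3-oxotetracosyl)-N-tosylglycinate | CCCCCCCCCCCCCCCCCCCCCC(=O)CCN(CC(=O)OC)S(=O)(=O)c1ccc(C)cc1 | intermediate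
11 | methyl 3-henicosyl-3-hydroxy-1-tosylpyrrolidine-2-carboxylate (racemic; both C2/C3 diastereomers) | CCCCCCCCCCCCCCCCCCCCCC1(O)CCN(S(=O)(=O)c2ccc(C)cc2)C1C(=O)OC | intermediate
12 | methyl 3-[(dichlorophosphoryl)oxy]-3-henicosyl-1-tosylpyrrolidine-2-carboxylate (racemic; both diastereomers) | CCCCCCCCCCCCCCCCCCCCCC1(OP(=O)(Cl)Cl)CCN(S(=O)(=O)c2ccc(C)cc2)C1C(=O)OC | intermediate
13 | methyl 3-henicosyl-1-tosyl-2,5-dihydro-1H-pyrrole-2-carboxylate (racemic) | CCCCCCCCCCCCCCCCCCCCCC1=CCN(S(=O)(=O)c2ccc(C)cc2)C1C(=O)OC | intermediate
14 | methyl 4-henicosyl-2H-pyrrole-5-carboxylate | CCCCCCCCCCCCCCCCCCCCCC1=CCN=C1C(=O)OC | intermediate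
15 | methyl 3-henicosyl-1H-pyrrole-2-carboxylate | CCCCCCCCCCCCCCCCCCCCCc1cc[nH]c1C(=O)OC | target

Total step count: 6. Longest linear sequence: 5 steps (steps 1, 2, 4, 5, 6); step 3 is a one-step branch.

Steps most likely to fail

Step 4 (key step). The enone may oligomerise under base, a second conjugate addition at C2 may compete with ring closure, or the aldol equilibrium may stall at the open-chain stage. The fallback replaces the Michael/aldol cascade by an enaminone condensation and sets out from 3 and 7. Amide 3 is treated with ethynylmagnesium bromide (THF, 0 °C, inverse quench into cold aqueous HCl) to give tetracos-1-yn-3-one F1. Glycine methyl ester, freed from 7 with Et3N in MeOH–THF at rt, adds to the alkyne terminus of F1 to give the hydrogen-bonded enaminone methyl N-[(1Z)-3-oxotetracos-1-en-1-yl]glycinate F2. NaOMe in MeOH–THF at reflux then closes C2–C3 by intramolecular Knoevenagel-type condensation of the glycine CH2 on the ketone, and loss of water should give the pyrrole directly. This fallback comes back to the route at 15, so steps 5 and 6 are not needed.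

Step 2. The released N,O-dimethylhydroxylamine may add to the new enone during the quench, or the enone may polymerise on concentration. The fallback forms the enone by oxidation, with no amine present, and sets out from 3. Reduction with LiAlH4 (THF, −40 to 0 °C) gives docosanal F3; addition of vinylmagnesium bromide 4 (THF, −78 °C) gives tetracos-1-en-3-ol F4 (racemic); oxidation of the allylic alcohol with Dess–Martin periodinane (CH2Cl2, NaHCO3, rt) comes back to the route at 6.

Step 5. Phosphorylation of the hindered tertiary hydroxyl may be sluggish, or chloride substitution and unselective elimination may compete. The fallback uses an ester-driven E1cB elimination in place of the E2 elimination and sets out from 11. Acetylation (Ac2O, DMAP, Et3N, CH2Cl2, rt to 40 °C) gives methyl 3-acetoxy-3-henicosyl-1-tosylpyrrolidine-2-carboxylate F5. DBU in toluene at 80 °C removes the C2 proton and expels acetate to give methyl 3-henicosyl-1-tosyl-4,5-dihydro-1H-pyrrole-2-carboxylate F6. NaOMe in MeOH–THF at reflux should then shift the double bond out of conjugation through the dienolate and eliminate sulfinate as in step 6. This fallback comes back to the route at 15 and replaces steps 5 and 6.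

Further compounds
F1 | step 4 | tetracos-1-yn-3-one | CCCCCCCCCCCCCCCCCCCCCC(=O)C#C
F2 | step 4 | methyl N-[(1Z)-3-oxotetracos-1-en-1-yl]glycinate | CCCCCCCCCCCCCCCCCCCCCC(=O)/C=C\NCC(=O)OC
F3 | step 2 | docosanal | CCCCCCCCCCCCCCCCCCCCCC=O
F4 | step 2 | tetracos-1-en-3-ol (racemic) | CCCCCCCCCCCCCCCCCCCCCC(O)C=C
F5 | step 5 | methyl 3-acetoxy-3-henicosyl-1-tosylpyrrolidine-2-carboxylate (racemic; both diastereomers) | CCCCCCCCCCCCCCCCCCCCCC1(OC(C)=O)CCN(S(=O)(=O)c2ccc(C)cc2)C1C(=O)OC
F6 | step 5 | methyl 3-henicosyl-1-tosyl-4,5-dihydro-1H-pyrrole-2-carboxylate | CCCCCCCCCCCCCCCCCCCCCC1=C(C(=O)OC)N(S(=O)(=O)c2ccc(C)cc2)CC1
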